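All runs are calculated for an exercise, and the scatter is random.

If a flask stands at equilibrium with crystals J in it, find the product of L and E there, and carry that product to the next flask at the same temperature with crystals J standing. Here the flask is teal, followed to the asked time, and blue is an earlier, colder run with less E.

all flasks: L 0.16 M; Z 0.83 mM
- teal: E 0.176 M; temperature 25 °C; the very flask that is asked about, followed so far
- blue: E 0.12 M; temperature 10 °C; run made earlier
- flask: E 0.176 M; temperature 25 °C; time 15 h

| run | time / min | Q / % | L / % |
|---|---|---|---|
| teal | 50.0 | 58 | 43 |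
| teal | 150 | 60 | 41 |
| teal | 240 | 59 | 40 |
| teal | 360 | 59 | 41 |
| teal | 600 | 58 | 37 |
| teal | 720 | 61 | 38 |
| teal | 900 | 59 | 38 |
| blue | 8.00 | 28 | 75 |
| blue | 12.0 | 38 | 64 |
| blue | 20.0 | 46 | 54 |
| blue | 30.0 | 55 | 47 |
| blue | 40.0 | 57 | 41 |
| blue | 60.0 | 61 | 38 |
| blue | 120 | 67 | 31 |

(readings scatter by 1.5 percentage points)

- percent here means L units held: one X counts as two
- what is said of Q includes J
- J is a solid; its amount is given per volume of the solution
- what is added takes up no volume worth counting
- steps under discussion: L + Z <-> D; E + D <-> G; G <-> Z + Q; J <-> Q; L + D -> X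

* Q, in percent of the L first charged, at 15 h
* what to do for the largest gain in Q; "none" if nothing gains more than 2 percentage points (Tuesday's / Thursday's / Sunday's / Wednesday's / none)
* Q present, in percent of the L first charged, after Thursday's
* Q present, in percent of the L first charged, after Wednesday's

- Tuesday's: change nothing and wait 15 h more
- Thursday's: at 15 h raise the temperature by 25 K, then wait 15 h
- Sunday's: at 15 h add Z, 100 % of the amount charged, then wait 15 h
- Wednesday's: at 15 h add E, 50.0 % of the amount charged, then wait 15 h

Climb the time scales, fastest first. Blue passes half of its last Q between 8.00 min and 12.0 min. Teal, warmer and with more E, already reads 58 % at 50.0 min. From there to 900 min, teal's Q moves 1 percentage point, less than the scatter of 1.5 points. The asked time is that last reading, so take the mean of the seven, 59.1 %, as my figure for now. The catalyst forms can hold 1.04 % of the L charged at the very most, so count L as the rest of the charge.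

Read the flat line as equilibrium (thermodynamic control). Add the three catalytic steps: L and E give Q, and Z comes back. Assume crystals J stand in teal, which is a guess, since the readings count J inside Q. Dissolved Q then stays at its solubility, so at fixed temperature L times E stays too. Call this the standing product: L left times E left, both as fractions of the L charged, 0.208.

Use it. Waiting and extra Z leave it alone, so expect no gain from either. Blue, colder and still rising at its last reading, gives 0.0264 there, less than teal's, so expect heat to cost Q; I set no figure on that. Adding E while holding the product gives 76.5 %, so my choice is Wednesday's.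

The forecast gives 59 % now, Wednesday's as best, 35 % after Thursday's and 73 % after Wednesday's, lower than my figure. It writes: “Extra Z would change nothing, and neither would waiting.”

    L + Z ⇌ D (K = 2.30 L mol⁻¹, k = 49.0 L mol⁻¹ s⁻¹, Ea = 51.0 kJ mol⁻¹, ΔH = −62.0 kJ mol⁻¹)
    E + D ⇌ G (K = 118 L mol⁻¹, k = 8.41 L mol⁻¹ s⁻¹, Ea = 41.0 kJ mol⁻¹, ΔH = −62.0 kJ mol⁻¹)
    G ⇌ Z + Q (K = 0.0612 M, k = 2.00 s⁻¹, Ea = 61.0 kJ mol⁻¹, ΔH = 2.00 kJ mol⁻¹)
    J ⇌ Q, rate k4*(cs4 - [Q]) while solid is left; crystals form when [Q] > cs4 (solubility = 0.0850 M, k = 0.153 s⁻¹)
    L + D → X (k = 0.00782 L mol⁻¹ s⁻¹, Ea = 68.0 kJ mol⁻¹)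
    (constants at 25 °C)

The flask gives 59.5 % now, and Wednesday's gains 17 points, ending at 76.5 %. Thursday's ends at 5.74 %, 29 points under the forecast. At 900 min the flask holds J at 6.38 % of the L charged, and its standing product is 0.200. Now take the neighbour, the same flask with 0.44 M of E. Held at 0.208, the product gives Q 88.8 %. That neighbour ends with Q 88.8 %, J 35.7 % and L 10.8 %, and with E at 67.6 % of its own charge, a standing product of 0.200.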